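(The constants stand for no real mixture; no experiment stands behind them.)

At 58.6 min this flask has 50% of its substrate converted, and that is long enough for the catalyst to leak out of its working round into the dormant form, an off-cycle form.

substrate 0.059 M; reagent 0.0708 M; free catalyst 2.9 mM

    substrate + free catalyst → catalyst intermediate A (k1 = 0.18 M⁻¹ s⁻¹)
    catalyst intermediate A ⇌ catalyst intermediate B (K2 = 0.68, k2 = 0.94 s⁻¹)
    reagent + catalyst intermediate B ⇌ catalyst intermediate C (K3 = 23 M⁻¹, k3 = 0.52 M⁻¹ s⁻¹)
    catalyst intermediate C → free catalyst + target (k4 = 0.044 s⁻¹)
    free catalyst ⇌ dormant form (K5 = 1.1, k5 = 4.1 × 10⁻⁴ s⁻¹)

1. apparent order in free catalyst when 50% of the substrate are converted (percent change of the rate of making target for one percent more free catalyst charged)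

Work with the fraction of catalyst left in the round, not the fraction gone dormant. The setting you turn is the catalyst charge.

1. Fix the conversion. Neglecting what the catalyst holds, [substrate] is then 29.5 mM and [reagent] 41.3 mM. With that neglect, a larger catalyst charge doesn't change those two.

2. Balance the round at those concentrations, a steady state. Catalyst intermediate B comes to 0.374 of free catalyst, so free catalyst is 48.9% of the round.

3. Add the leak, taking that share as constant. The dormant form tops out at 35.0% of the charge and approaches it at 0.0344 min⁻¹. Your flask has had 2.01 of those time units, so the fraction left in the round at that conversion is 69.7%.

4. Turn the charge up one percent. At fixed conversion the rate follows charge times fraction left. Conversion counts catalyst-time, so the cut in arrival time, in percent, is 1.15 times the charge added. Arriving sooner raises the fraction left, which gives an order of 1.15.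

5. Check it. The forecast says 1.17, slightly above my figure, on the grounds that “a larger charge gets there sooner with less lost”. The flask gives 1.2, above first order, as reckoned.

At 10.0 min in this flask, substrate took free catalyst 22 times as fast as the forward leak into the dormant form, yet the dormant form stood at 9.92% of the catalyst charged and reached 34.7% at 100 min. Carried to that later time, the fraction left in the round comes to 66.1%, and the four round forms read there add up to 65.3% of the catalyst charged.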